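Late in the blue flask target keeps falling while side product stands still, and your next charge of partner hangs on that loss.

in all of them: starting material 0.20 mM

|  | partner | remark | time |
|---|---|---|---|
| blue | 1.2 equiv | the very flask that is asked about, followed so far |  |
| violet | 0.80 equiv | run made earlier |  |
| flask | 1.20 equiv |  | 2.5 min |

- blue (time / s: side product / %, target / %): 10.0: 8.0, 25.6; 15.0: 11.1, 26.7; 30.0: 14.6, 20.5; 40.0: 16.6, 16.7; 60.0: 16.8, 9.7
- violet (time / s: side product / %, target / %): 10.0: 5.7, 30.2; 25.0: 10.2, 35.7; 50.0: 11.1, 29.7; 80.0: 11.0, 24.6; 120: 11.5, 21.7

(each reading ± 0.5 percentage points)

1. share of side product in side product plus target at 0.50 s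
2. share of side product in side product plus target at 8.0 s
3. share of side product in side product plus target at 2.5 min

- what was read earlier has a scatter of 0.5 percentage points, one standard deviation

My reckoning assumes that partner also consumes target, one for one, to give an over-reaction product, and that each side product takes up one partner as well. Once starting material is consumed, partner left minus target left, both in percent of the starting material charged, is then a fixed gap: the excess of partner over one equivalent. It is 20.0% in the blue run, and in the violet run target stands above partner by 20.0%, which is target's floor there.

With a rate proportional to partner times target, the logarithm of the larger of the two over the smaller climbs steadily, at a constant times the gap. The violet readings from 80.0 s to 120 s give k_O = 0.544 mM⁻¹ s⁻¹, the second-order constant of target loss to partner. It is rough: a scatter of 0.5 percentage points sits on a partner figure, at 120 s, of only 1.7 points.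

Carried from the blue reading at 60.0 s, k_O gives my estimate of 0.967% target at 2.5 min. With side product at its read 16.8%, my estimate of the late share is 94.6%. So I would not repeat this charge: on these assumptions, below one equivalent, partner is the limiting reagent and target keeps a floor.

The forecast gave 12%, 21.5% and 90%, the last a little below mine, on the words “Side product stays near 17.5%, giving a share near 90%”.

The flask gives 2.03%, 21.0% and 93.5%, with target at 1.14% at 2.50 min.

    starting material → target (k = 0.0580 s⁻¹)
    starting material ⇌ intermediate (K = 0.800, k = 0.0600 s⁻¹)
    partner + intermediate → side product (k = 340 M⁻¹ s⁻¹)
    intermediate → target (k = 0.0770 s⁻¹)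
    partner + target → over-reaction product (k = 530 M⁻¹ s⁻¹)

In this flask the half-life of target against partner, 0.17 min at 0.343 min, is far shorter than the 2.5 min of the run, and k_O with partner at 22.6% of its charge at 1.25 min still gives a half-life of 0.392 min, while over-reaction product ends at 82.4%. With 0.480 equiv of partner, k_O against target at its floor of 52.0% gives partner a half-life of 12.3 s, shorter than the run, and that neighbour flask ends with partner at 0.0305% of its charge and target at 52.0%.

Readings and results stem from a simulated flask on assumed constants.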